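**Strategy.** Everything rests on taking ring A apart last. In the target, C8 (bearing the stereogenic 1-arylethyl group) is bonded to C8a, the carbon that carries O1, and C5 is bonded to C4a, so ring A is a resorcinol fused to the C4a–C8a edge of ring C. Cutting C7–C8 and C5–C6 leaves an acetyl unit and a fully substituted 4-pyranone: (S)-2-arylpropyl chain at C2, methyl ester at C3, benzyloxy at C5, protected guaiacyl ring at C6. One anionic operation acetylates the side-chain methylene and closes the resulting methyl ketone onto the ester, building and aromatising ring A with the 8-substitution pattern fixed in advance. The stereocentre stems from a rhodium-catalysed conjugate arylation.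

Key step: step 10

Assumption: the facial sense of the conjugate arylation is taken from the established behaviour of E-crotonates, where (S)-BINAP leads to the R ester, so (R)-BINAP is specified.

Step 1
Reactants: 1 4-bromo-2,6-dimethoxyphenol
Product: 2 2-(benzyloxy)-5-bromo-1,3-dimethoxybenzene
Conditions: BnBr (1.2 equiv), K2CO3 (2 equiv), DMF, 60 °C
Reagents that add atoms: benzyl bromide, BrCc1ccccc1
Why: Williamson ether synthesis, in which the phenoxide displaces bromide; the benzyl ether should survive organolithium, amide base and magnesium salts and is removed only in the last step.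

Step 2
Reactants: 2 2-(benzyloxy)-5-bromo-1,3-dimethoxybenzene
Product: 5 [4-(benzyloxy)-3,5-dimethoxyphenyl]boronic acid, via aryllithium 3 (not isolated), via lithium arylborate 4 (not isolated)
Conditions: n-BuLi (1.1 equiv), THF, −78 °C; B(OiPr)3 (1.5 equiv), −78 °C → rt; 1 M HCl
Reagents that add atoms: triisopropyl borate, CC(C)OB(OC(C)C)OC(C)C; water, O; n-butyllithium, [Li]CCCC (lithium of 3 and 4 only)
Why: Bromine–lithium exchange is faster than any attack on the ethers at −78 °C, and borylation of the aryllithium followed by mild acid hydrolysis is the standard route to an arylboronic acid.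

Step 3
Reactants: 5 [4-(benzyloxy)-3,5-dimethoxyphenyl]boronic acid, 6 methyl (E)-but-2-enoate
Product: 7 methyl (3S)-3-[4-(benzyloxy)-3,5-dimethoxyphenyl]butanoate
Conditions: Rh(acac)(C2H4)2 (3 mol %), (R)-BINAP (4.5 mol %), 5 (1.5 equiv), dioxane/H2O 10:1, 100 °C
Reagents that add atoms: none
Why: Hayashi–Miyaura asymmetric conjugate addition, in which the aryl–rhodium species held by (R)-BINAP should insert the E-enoate on its alpha-re face and so set the S configuration at C3 before water releases the ester.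

Step 4
Reactants: 7 methyl (3S)-3-[4-(benzyloxy)-3,5-dimethoxyphenyl]butanoate
Product: 8 (3S)-3-[4-(benzyloxy)-3,5-dimethoxyphenyl]butanoic acid
Conditions: LiOH (3 equiv), THF/MeOH/H2O, rt; 1 M HCl
Reagents that add atoms: lithium hydroxide, [Li+].[OH-]
Why: Plain saponification, in which the stereocentre is beta to the carbonyl group, carries no acidic hydrogen and therefore cannot epimerise.

Step 5
Reactants: 8 (3S)-3-[4-(benzyloxy)-3,5-dimethoxyphenyl]butanoic acid, 9 potassium methyl malonate
Product: 11 methyl (5S)-5-[4-(benzyloxy)-3,5-dimethoxyphenyl]-3-oxohexanoate, via acyl imidazolide 10 (not isolated)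
Conditions: CDI (1.1 equiv), THF, rt; then 9 (1.8 equiv), MgCl2 (1.8 equiv), Et3N (2.5 equiv), MeCN, rt; 1 M HCl
Reagents that add atoms: 1,1'-carbonyldiimidazole, O=C(n1ccnc1)n1ccnc1 (imidazolyl group of 10 only)
Why: Masamune–Brooks homologation, in which the acyl imidazolide acylates the magnesium enolate of the malonate half-ester and loss of CO2 gives the β-keto ester under nearly neutral conditions.

Step 6
Reactants: 12 4-(benzyloxy)-3-methoxybenzoic acid, 13 methyl 2-(benzyloxy)acetate
Product: 15 methyl 2-(benzyloxy)-3-[4-(benzyloxy)-3-methoxyphenyl]-3-oxopropanoate, via aroyl chloride 14 (not isolated)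
Conditions: 12, (COCl)2 (1.2 equiv), DMF (cat.), CH2Cl2, rt, evaporate; 13 (2.1 equiv), LiN(iPr)2 (2.1 equiv), THF, −78 °C, then 14; 1 M HCl
Reagents that add atoms: oxalyl chloride, O=C(Cl)C(=O)Cl (chlorine of 14 only)
Why: Crossed Claisen acylation of a preformed lithium ester enolate by a non-enolisable aroyl chloride, with the second equivalent of enolate taking up the acidic proton of the product.

Step 7
Reactants: 15 methyl 2-(benzyloxy)-3-[4-(benzyloxy)-3-methoxyphenyl]-3-oxopropanoate
Product: 16 methyl 2-(benzyloxy)-3-[4-(benzyloxy)-3-methoxyphenyl]-3-chloroprop-2-enoate (E/Z mixture)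
Conditions: Ph3PCl2 (1.5 equiv), Et3N (2 equiv), CH2Cl2, 0 °C → reflux
Reagents that add atoms: dichlorotriphenylphosphorane, ClP(Cl)(c1ccccc1)(c1ccccc1)c1ccccc1
Why: Deoxychlorination of an enolisable β-keto ester, in which the enolate oxygen binds phosphorus and chloride replaces the oxyphosphonium group by addition–elimination; both alkene isomers are usable because the later ring closure passes through a freely rotating enolate.

Step 8
Reactants: 16 methyl 2-(benzyloxy)-3-[4-(benzyloxy)-3-methoxyphenyl]-3-chloroprop-2-enoate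
Product: 17 2-(benzyloxy)-3-[4-(benzyloxy)-3-methoxyphenyl]-3-chloroprop-2-enoic acid
Conditions: LiOH (3 equiv), THF/MeOH/H2O, rt → 40 °C; 1 M HCl
Reagents that add atoms: lithium hydroxide, [Li+].[OH-]
Why: Saponification of the methyl ester, tolerated because the tetrasubstituted, donor-flanked chloroalkene has no alpha hydrogen for elimination and is a poor acceptor for hydroxide.

Step 9
Reactants: 17 2-(benzyloxy)-3-[4-(benzyloxy)-3-methoxyphenyl]-3-chloroprop-2-enoic acid, 11 methyl (5S)-5-[4-(benzyloxy)-3,5-dimethoxyphenyl]-3-oxohexanoate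
Product: 20 methyl 5-(benzyloxy)-6-[4-(benzyloxy)-3-methoxyphenyl]-2-{(2S)-2-[4-(benzyloxy)-3,5-dimethoxyphenyl]propyl}-4-oxo-4H-pyran-3-carboxylate, via acid chloride 18 (not isolated), via open-chain tricarbonyl compound 19 (not isolated)
Conditions: 17, (COCl)2 (1.2 equiv), DMF (cat.), CH2Cl2, 0 °C → rt, evaporate; 11, MgCl2 (1.5 equiv), pyridine (2.5 equiv), CH2Cl2, 0 °C → rt; dilute HCl wash; K2CO3 (2 equiv), DMF, 50 °C
Reagents that add atoms: oxalyl chloride, O=C(Cl)C(=O)Cl (acyl chlorine of 18 only)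
Why: Chelate-directed C-acylation of the magnesium β-keto ester enolate followed by intramolecular vinylic substitution (6-endo oxa-Michael addition of the ketone enolate oxygen, then loss of chloride), the vinylogous counterpart of the chromone-3-carboxylate synthesis from 2-halobenzoyl chlorides.

Step 10
Reactants: 20 methyl 5-(benzyloxy)-6-[4-(benzyloxy)-3-methoxyphenyl]-2-{(2S)-2-[4-(benzyloxy)-3,5-dimethoxyphenyl]propyl}-4-oxo-4H-pyran-3-carboxylate, 21 1-acetylimidazole
Product: 24 3-(benzyloxy)-2-[4-(benzyloxy)-3-methoxyphenyl]-8-{(1R)-1-[4-(benzyloxy)-3,5-dimethoxyphenyl]ethyl}-5,7-dihydroxy-4H-chromen-4-one, via lithium dienolate 22 (not isolated), via methyl ketone 23 (not isolated)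
Conditions: LiN(iPr)2 (1.05 equiv), THF, −78 °C; 21 (1.2 equiv), −78 → −20 °C; LiN(iPr)2 (4 equiv), −78 → 0 °C; 1 M HCl
Reagents that add atoms: lithium diisopropylamide, [Li+].CC(C)[N-]C(C)C (lithium of 22 only)
Why: Proposed new method: LiN(iPr)2 (one equivalent) removes a proton from the side-chain CH2 (future C8), which is acidified vinylogously by the C4 ketone and by the C3 ester, dienolate 22 is acetylated at carbon by 21 (bond C8–C7), and further LiN(iPr)2 turns 23 into its dianion, whose terminal carbon (C6) attacks the neighbouring ester (bond C6–C5), so that loss of methoxide and double enolisation deliver the aromatic ring irreversibly. The closest known reaction types are the acylation of ortho-toluate carbanions followed by Dieckmann closure to naphthalene-1,3-diols, the Staunton–Weinreb annulation and the gamma-acylation of dioxinone dienolates by N-acyl azoles, none of which has been run on a 4-pyranone-3-carboxylate. Ring A closes in the 6-exo-trig mode at the ester carbonyl. No stereocentre is formed, since C8 ends up planar, and the existing centre is never alpha to a carbonyl group, so it keeps its geometry while its descriptor changes from S to R only because aromatic C8 outranks the syringyl carbon. The acyl imidazole and the staged addition of base replace a plain acetate ester, which excess amide would enolise and which is too weak an electrophile for this hindered, doubly stabilised carbanion, whereas imidazolide set free from 21 mops up the acidic C8 proton of 23 and returns any O-acetyl product to the pool. The step needs closure through carbon and not through the enolate oxygen, which is secured by forming the dianion before warming and by the gain of aromaticity, and the 6-alkyl regioisomer is excluded because O1 already sits on C8a next to C8.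

Step 11
Reactants: 24 3-(benzyloxy)-2-[4-(benzyloxy)-3-methoxyphenyl]-8-{(1R)-1-[4-(benzyloxy)-3,5-dimethoxyphenyl]ethyl}-5,7-dihydroxy-4H-chromen-4-one
Product: 25 3,5,7-trihydroxy-2-(4-hydroxy-3-methoxyphenyl)-8-[(1R)-1-(4-hydroxy-3,5-dimethoxyphenyl)ethyl]-4H-chromen-4-one
Conditions: H2 (1 atm), Pd/C (10 wt% Pd), EtOAc/MeOH, rt
Reagents that add atoms: none
Why: Hydrogenolysis of the three benzyl ethers under neutral conditions, to which the tetrasubstituted C2–C3 alkene, the methyl ethers and the diarylethane C–C bonds are inert, so the stereocentre is untouched.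

**Compound list**

1 | 4-bromo-2,6-dimethoxyphenol | COc1cc(Br)cc(OC)c1O | starting material
2 | 2-(benzyloxy)-5-bromo-1,3-dimethoxybenzene | COc1cc(Br)cc(OC)c1OCc1ccccc1 | intermediate
3 | [4-(benzyloxy)-3,5-dimethoxyphenyl]lithium (not isolated) | [Li]c1cc(OC)c(OCc2ccccc2)c(OC)c1 | intermediate
4 | lithium [4-(benzyloxy)-3,5-dimethoxyphenyl]tri(propan-2-yloxy)borate (not isolated) | [Li+].COc1cc([B-](OC(C)C)(OC(C)C)OC(C)C)cc(OC)c1OCc1ccccc1 | intermediate
5 | [4-(benzyloxy)-3,5-dimethoxyphenyl]boronic acid | COc1cc(B(O)O)cc(OC)c1OCc1ccccc1 | intermediate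
6 | methyl (E)-but-2-enoate (methyl crotonate) | C/C=C/C(=O)OC | starting material
7 | methyl (3S)-3-[4-(benzyloxy)-3,5-dimethoxyphenyl]butanoate | COC(=O)C[C@H](C)c1cc(OC)c(OCc2ccccc2)c(OC)c1 | intermediate
8 | (3S)-3-[4-(benzyloxy)-3,5-dimethoxyphenyl]butanoic acid | OC(=O)C[C@H](C)c1cc(OC)c(OCc2ccccc2)c(OC)c1 | intermediate
9 | potassium methyl malonate (potassium 3-methoxy-3-oxopropanoate) | [K+].COC(=O)CC([O-])=O | starting material
10 | (3S)-3-[4-(benzyloxy)-3,5-dimethoxyphenyl]-1-(1H-imidazol-1-yl)butan-1-one (not isolated) | O=C(C[C@H](C)c1cc(OC)c(OCc2ccccc2)c(OC)c1)n1ccnc1 | intermediate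
11 | methyl (5S)-5-[4-(benzyloxy)-3,5-dimethoxyphenyl]-3-oxohexanoate | COC(=O)CC(=O)C[C@H](C)c1cc(OC)c(OCc2ccccc2)c(OC)c1 | intermediate
12 | 4-(benzyloxy)-3-methoxybenzoic acid | COc1cc(C(=O)O)ccc1OCc1ccccc1 | starting material
13 | methyl 2-(benzyloxy)acetate | COC(=O)COCc1ccccc1 | starting material
14 | 4-(benzyloxy)-3-methoxybenzoyl chloride (not isolated) | COc1cc(C(=O)Cl)ccc1OCc1ccccc1 | intermediate
15 | methyl 2-(benzyloxy)-3-[4-(benzyloxy)-3-methoxyphenyl]-3-oxopropanoate (racemic) | COC(=O)C(OCc1ccccc1)C(=O)c1ccc(OCc2ccccc2)c(OC)c1 | intermediate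
16 | methyl 2-(benzyloxy)-3-[4-(benzyloxy)-3-methoxyphenyl]-3-chloroprop-2-enoate (E/Z mixture) | COC(=O)C(OCc1ccccc1)=C(Cl)c1ccc(OCc2ccccc2)c(OC)c1 | intermediate
17 | 2-(benzyloxy)-3-[4-(benzyloxy)-3-methoxyphenyl]-3-chloroprop-2-enoic acid (E/Z mixture) | OC(=O)C(OCc1ccccc1)=C(Cl)c1ccc(OCc2ccccc2)c(OC)c1 | intermediate
18 | 2-(benzyloxy)-3-[4-(benzyloxy)-3-methoxyphenyl]-3-chloroprop-2-enoyl chloride (not isolated) | O=C(Cl)C(OCc1ccccc1)=C(Cl)c1ccc(OCc2ccccc2)c(OC)c1 | intermediate
19 | methyl (5S)-2-{2-(benzyloxy)-3-[4-(benzyloxy)-3-methoxyphenyl]-3-chloroprop-2-enoyl}-5-[4-(benzyloxy)-3,5-dimethoxyphenyl]-3-oxohexanoate (not isolated) | COC(=O)C(C(=O)C[C@H](C)c1cc(OC)c(OCc2ccccc2)c(OC)c1)C(=O)C(OCc1ccccc1)=C(Cl)c1ccc(OCc2ccccc2)c(OC)c1 | intermediate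
20 | methyl 5-(benzyloxy)-6-[4-(benzyloxy)-3-methoxyphenyl]-2-{(2S)-2-[4-(benzyloxy)-3,5-dimethoxyphenyl]propyl}-4-oxo-4H-pyran-3-carboxylate | COC(=O)c1c(C[C@H](C)c2cc(OC)c(OCc3ccccc3)c(OC)c2)oc(-c2ccc(OCc3ccccc3)c(OC)c2)c(OCc2ccccc2)c1=O | intermediate
21 | 1-acetylimidazole | CC(=O)n1ccnc1 | starting material
22 | lithium dienolate of 20, drawn as the 4-oxido-2-alkylidene-2H-pyran (not isolated) | [Li+].COC(=O)C1=C([O-])C(OCc2ccccc2)=C(c2ccc(OCc3ccccc3)c(OC)c2)OC1=C[C@H](C)c1cc(OC)c(OCc2ccccc2)c(OC)c1 | intermediate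
23 | methyl 5-(benzyloxy)-6-[4-(benzyloxy)-3-methoxyphenyl]-2-{(2S)-2-[4-(benzyloxy)-3,5-dimethoxyphenyl]-4-oxopentan-3-yl}-4-oxo-4H-pyran-3-carboxylate (present as its lithium enolate, not isolated) | COC(=O)c1c(C(C(C)=O)[C@H](C)c2cc(OC)c(OCc3ccccc3)c(OC)c2)oc(-c2ccc(OCc3ccccc3)c(OC)c2)c(OCc2ccccc2)c1=O | intermediate
24 | 3-(benzyloxy)-2-[4-(benzyloxy)-3-methoxyphenyl]-8-{(1R)-1-[4-(benzyloxy)-3,5-dimethoxyphenyl]ethyl}-5,7-dihydroxy-4H-chromen-4-one | COc1cc(-c2oc3c([C@H](C)c4cc(OC)c(OCc5ccccc5)c(OC)c4)c(O)cc(O)c3c(=O)c2OCc2ccccc2)ccc1OCc1ccccc1 | intermediate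
25 | 3,5,7-trihydroxy-2-(4-hydroxy-3-methoxyphenyl)-8-[(1R)-1-(4-hydroxy-3,5-dimethoxyphenyl)ethyl]-4H-chromen-4-one (CNP0261887.1) | COc1cc(-c2oc3c([C@H](C)c4cc(OC)c(O)c(OC)c4)c(O)cc(O)c3c(=O)c2O)ccc1O | target

Total step count: 11. Longest linear sequence: 8 (steps 1, 2, 3, 4, 5, 9, 10, 11).

**Steps most likely to fail**

**Step 10.**
- What may go wrong:
  - slow or oxygen-centred acetylation of the hindered, doubly stabilised carbanion;
  - closure of the acetylated intermediate through its enolate oxygen instead of carbon;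
  - opening of the pyranone ring by conjugate attack of amide, imidazolide or alkoxide.
- Fallback: ring A first, known chemistry only. It sets out from 5 and 15 and returns at 25.
  - Purchased 5,7-dihydroxycoumarin is benzylated (BnBr, K2CO3, DMF) to 5,7-bis(benzyloxy)-2H-chromen-2-one F1.
  - Hayashi–Miyaura addition of 5 to F1 with Rh(acac)(C2H4)2 and (R)-SEGPHOS is a reaction established for coumarins. By the same facial model as step 3 it should give (4R)-5,7-bis(benzyloxy)-4-[4-(benzyloxy)-3,5-dimethoxyphenyl]chroman-2-one F2, in which the lactone oxygen marks the future O1.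
  - iBu2AlH in toluene at −78 °C gives (4R)-5,7-bis(benzyloxy)-4-[4-(benzyloxy)-3,5-dimethoxyphenyl]chroman-2-ol F3.
  - Tsuji–Wilkinson decarbonylation of the open hydroxy-aldehyde form of F3 with RhCl(PPh3)3 in hot toluene turns the CH2CHO arm into the methyl group. It also frees the single phenol, giving 3,5-bis(benzyloxy)-2-{(1R)-1-[4-(benzyloxy)-3,5-dimethoxyphenyl]ethyl}phenol F4.
  - Thermal condensation of F4 with β-keto ester 15 (Mentzer chromone synthesis, diphenyl ether, about 240 °C) acylates the only free position ortho to that phenol and closes ring C. The product is 3,5,7-tris(benzyloxy)-2-[4-(benzyloxy)-3-methoxyphenyl]-8-{(1R)-1-[4-(benzyloxy)-3,5-dimethoxyphenyl]ethyl}-4H-chromen-4-one F5.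
  - Hydrogenolysis under the conditions of step 11 then gives 25.

**Step 9.**
- What may go wrong:
  - acylation of the magnesium enolate on oxygen instead of carbon;
  - decay of the acid chloride before it is consumed;
  - slow vinylic substitution, because the chlorine-bearing carbon is flanked by two donor groups.
- Fallback: a triketone cyclodehydration that needs no vinyl chloride. It sets out from 8 and 14 and returns at 20.
  - Acid 8 is converted with (COCl)2 and catalytic DMF into (3S)-3-[4-(benzyloxy)-3,5-dimethoxyphenyl]butanoyl chloride F6.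
  - Separately, the dianion of purchased methyl 4-(benzyloxy)-3-oxobutanoate (NaH, then n-BuLi, THF, −78 °C, used in excess) is aroylated at C4 by 14. This gives methyl 4-(benzyloxy)-5-[4-(benzyloxy)-3-methoxyphenyl]-3,5-dioxopentanoate F7.
  - C-acylation of F7 by F6 with MgCl2 and pyridine should settle at C2, because only that product keeps an enolisable, chelating tricarbonyl unit. It gives methyl (5S)-2-{2-(benzyloxy)-3-[4-(benzyloxy)-3-methoxyphenyl]-3-oxopropanoyl}-5-[4-(benzyloxy)-3,5-dimethoxyphenyl]-3-oxohexanoate F8.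
  - Acid-catalysed cyclodehydration of the 1,3,5-triketone unit of F8 (p-TsOH, toluene, removal of water) closes the same pyranone 20.

**Step 7.**
- What may go wrong:
  - incomplete activation of a hindered, weakly enolised keto ester;
  - competing chlorination at the alpha carbon;
  - loss of a benzyl ether under the halophosphonium conditions.
- Fallback: chloroformylation of the ketone in place of deoxychlorination of the keto ester. It sets out from 15 and returns at 17.
  - Krapcho dealkoxycarbonylation (LiCl, wet DMSO, 130 °C) gives 2-(benzyloxy)-1-[4-(benzyloxy)-3-methoxyphenyl]ethan-1-one F9.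
  - Vilsmeier–Haack–Arnold chloroformylation (POCl3, DMF, 0 → 60 °C) gives 2-(benzyloxy)-3-[4-(benzyloxy)-3-methoxyphenyl]-3-chloroprop-2-enal F10.
  - Pinnick oxidation (NaClO2, NaH2PO4, 2-methylbut-2-ene, t-BuOH/H2O) gives acid 17 directly, so step 8 is no longer needed.

**Further compounds**

F1 | step 10 | 5,7-bis(benzyloxy)-2H-chromen-2-one | O=c1ccc2c(OCc3ccccc3)cc(OCc3ccccc3)cc2o1
F2 | step 10 | (4R)-5,7-bis(benzyloxy)-4-[4-(benzyloxy)-3,5-dimethoxyphenyl]chroman-2-one | O=C1C[C@H](c2cc(OC)c(OCc3ccccc3)c(OC)c2)c2c(OCc3ccccc3)cc(OCc3ccccc3)cc2O1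
F3 | step 10 | (4R)-5,7-bis(benzyloxy)-4-[4-(benzyloxy)-3,5-dimethoxyphenyl]chroman-2-ol | OC1C[C@H](c2cc(OC)c(OCc3ccccc3)c(OC)c2)c2c(OCc3ccccc3)cc(OCc3ccccc3)cc2O1
F4 | step 10 | 3,5-bis(benzyloxy)-2-{(1R)-1-[4-(benzyloxy)-3,5-dimethoxyphenyl]ethyl}phenol | C[C@H](c1cc(OC)c(OCc2ccccc2)c(OC)c1)c1c(O)cc(OCc2ccccc2)cc1OCc1ccccc1
F5 | step 10 | 3,5,7-tris(benzyloxy)-2-[4-(benzyloxy)-3-methoxyphenyl]-8-{(1R)-1-[4-(benzyloxy)-3,5-dimethoxyphenyl]ethyl}-4H-chromen-4-one | COc1cc(-c2oc3c([C@H](C)c4cc(OC)c(OCc5ccccc5)c(OC)c4)c(OCc4ccccc4)cc(OCc4ccccc4)c3c(=O)c2OCc2ccccc2)ccc1OCc1ccccc1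
F6 | step 9 | (3S)-3-[4-(benzyloxy)-3,5-dimethoxyphenyl]butanoyl chloride | O=C(Cl)C[C@H](C)c1cc(OC)c(OCc2ccccc2)c(OC)c1
F7 | step 9 | methyl 4-(benzyloxy)-5-[4-(benzyloxy)-3-methoxyphenyl]-3,5-dioxopentanoate | COC(=O)CC(=O)C(OCc1ccccc1)C(=O)c1ccc(OCc2ccccc2)c(OC)c1
F8 | step 9 | methyl (5S)-2-{2-(benzyloxy)-3-[4-(benzyloxy)-3-methoxyphenyl]-3-oxopropanoyl}-5-[4-(benzyloxy)-3,5-dimethoxyphenyl]-3-oxohexanoate | COC(=O)C(C(=O)C[C@H](C)c1cc(OC)c(OCc2ccccc2)c(OC)c1)C(=O)C(OCc1ccccc1)C(=O)c1ccc(OCc2ccccc2)c(OC)c1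
F9 | step 7 | 2-(benzyloxy)-1-[4-(benzyloxy)-3-methoxyphenyl]ethan-1-one | COc1cc(C(=O)COCc2ccccc2)ccc1OCc1ccccc1
F10 | step 7 | 2-(benzyloxy)-3-[4-(benzyloxy)-3-methoxyphenyl]-3-chloroprop-2-enal | O=CC(OCc1ccccc1)=C(Cl)c1ccc(OCc2ccccc2)c(OC)c1
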